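## Retrosynthetic overview

1. **Feature used.** On the cyclohexane ring C1–C6, the C1 ethyl, C2 methyl, C5 aryl and the C6–C7 bond into the spiro dienone ring (C6–C11) all lie on one face. An endo [4+2] of a ring-locked cis dienophile (C6=C1) with a diene C2–C5 whose two end groups point outward leaves exactly this pattern.
2. **Dienone ring (formed last).** C7=C8 comes from an aldol condensation and C11–OMe from methanol addition to a C11≡C10–C9(=O) ynone. The alkyne goes back to a C11 hydroxymethyl group and C7 to the lactone carbonyl.
3. **C6–C11 and the C1 ethyl.** C6–C11 comes from alkylation of the cis-fused lactone enolate on its convex face. The C1 ethyl comes from the acetal carbon by way of aldehyde and vinyl.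
4. **C3–Ar and C4–Me.** C3–Ar comes from arylcerium addition to a C3 ketone followed by hydride capture of the benzylic cation. C4–Me comes from methylation of the regiodefined C3–C4 enol ether.
5. **C1–C2 and C5–C6 (cyclohexane ring, formed first).** These come from a Diels–Alder reaction of a (2Z,4E)-3-silyloxy-5-arylpentadiene with (5R)-5-(l-menthyloxy)-2(5H)-furanone. Ring order: butenolide (temporary), cyclohexane, dienone.

Key step: step 5

**Convention.** Target numbering is used throughout. C7 is the former lactone carbonyl carbon, C11 is the carbon added at C6, and "acetal carbon" is the future CH2 of the ethyl group. With the cyclohexane drawn flat and C1→C6 running clockwise, β points toward the viewer and α away. In the target, C1-Et, C2-Me, C3-Ar, C5-Ar and C7 are α, while C4-Me and C11 are β. Ar = 2,4,5-trimethoxyphenyl; Men = (1R,2S,5R)-menthyl.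

**Remark on the chemistry (C4 methyl).** The C4 methyl is not carried on the diene.
- Any electrophile should reach C4 of the cycloadduct's enol ether from the β face, anti to the C5 aryl and to the endo lactone.
- A proton arriving there would push a pre-installed methyl to the α face, cis to the aryl.
- Equilibration could not correct this, because it would first epimerise the strained axial C2 methyl.
- With C4 unsubstituted, the same facial bias places an incoming methyl β, as required.

**Assumption.** Carbinol 16 is drawn with the aryl group β; its C3 configuration is erased in step 8. Compound 20 is an anomeric mixture.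

## Route

Step 1
Reactants: 1 2,4,5-trimethoxybenzaldehyde; 2 diethyl (2-oxobutyl)phosphonate
Product: 3 (E)-1-(2,4,5-trimethoxyphenyl)pent-1-en-3-one
Conditions: K2CO3, EtOH, 60 °C
Reagents that add atoms: none
Why: Horner–Wadsworth–Emmons olefination of a non-enolisable aryl aldehyde with a β-ketophosphonate should give the (E)-enone and, unlike an aldol with butanone, leaves no doubt about which α-carbon reacts.

Step 2
Reactants: 3 (E)-1-(2,4,5-trimethoxyphenyl)pent-1-en-3-one
Product: 4 tert-butyl(dimethyl){[(2Z,4E)-5-(2,4,5-trimethoxyphenyl)penta-2,4-dien-3-yl]oxy}silane (C2 methyl cis to OTBS; aryl trans to C3)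
Conditions: TBSOTf, Et3N, CH2Cl2, 0 °C
Reagents that add atoms: tert-butyldimethylsilyl triflate, CC(C)(C)[Si](C)(C)OS(=O)(=O)C(F)(F)F
Why: Soft enolisation (silyl triflate and amine) removes a proton from the only enolisable carbon, and the (Z)-silyl enol ether is favoured because it avoids allylic strain between the terminal methyl and the styryl chain, so methyl and aryl both sit outside on the s-cis diene.

Step 3
Reactants: 5 furfural
Product: 7 5-hydroxy-2(5H)-furanone (racemic lactol), via furfural endoperoxide 6 (not isolated)
Conditions: O2, hν (visible), rose bengal (cat.), MeOH, 0 °C → rt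
Reagents that add atoms: oxygen, O=O
Why: Dye-sensitised singlet-oxygen [4+2] addition to the furan followed by methanolytic loss of the formyl group is the standard preparation of this hydroxybutenolide.

Step 4
Reactants: 7 5-hydroxy-2(5H)-furanone; 8 (−)-menthol
Product: 9 (5R)-5-[(1R,2S,5R)-menthyloxy]-2(5H)-furanone
Conditions: CSA (cat.), toluene, reflux (Dean–Stark); crystallisation from petroleum ether, mother liquor re-equilibrated with acid
Reagents that add atoms: none
Why: Acid-catalysed acetalisation of the lactol gives both acetal epimers, and the (5R)-epimer should crystallise out while acid keeps the epimers in equilibrium, so the new acetal stereocentre is fixed by crystallisation of the menthol-derived diastereomer.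

Step 5
Reactants: 4 (2Z,4E)-silyloxy diene; 9 (5R)-menthyloxybutenolide
Product: 10 cycloadduct: γ-lactone acetal cis-fused on the α face of cyclohexene C1–C6 (H-1 and H-6 β); C3(OTBS)=C4H; C2-Me α; C5-Ar α; acetal carbon R with OMen trans to C2
Conditions: toluene (concentrated), BHT (cat.), 115 °C, sealed tube
Reagents that add atoms: none
Why: Concerted, asynchronous normal-demand [4+2] cycloaddition in which the C3 silyloxy group and the C5 aryl group both raise the HOMO coefficient at C2, so C2 bonds ahead to the electrophilic lactone β-carbon C1 while C5 closes onto the α-carbon C6, forming C1–C2 and C5–C6. The closest known reaction type is the thermal endo Diels–Alder reaction of 5-menthyloxy-2(5H)-furanone with 2-silyloxy- and 1-substituted butadienes. The cyclohexene ring C1–C6 is closed in one suprafacial–suprafacial event through a boat-like transition state, and the γ-lactone ends cis-fused because its C6=C1 double bond is a ring-locked cis alkene. C1 and C6 are controlled by the auxiliary, the diene adding to the butenolide face anti to the menthyloxy group on the acetal carbon, while C2 and C5 are controlled by the (2Z,4E) geometry of 4 (methyl and aryl both outside) combined with the endo orientation of the lactone carbonyl, which places C2-Me, C5-Ar, the acetal carbon and C7 together on the α face. The step therefore needs regio-, endo/exo- and π-facial selectivity, secured in turn by the matched C3-oxygen and C5-aryl donors, by secondary overlap of the lactone carbonyl with C3–C4 (helped by the absence of a C4 substituent above it) and by the bulky menthyloxy group next to C1. The adduct keeps a regiodefined C3–C4 silyl enol ether for the next step.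

Step 6
Reactants: 10 cycloadduct
Product: 12 C3 ketone of the same bicycle; C4-Me β (trans to C5-Ar); C2-Me α retained, via ammonium enolate 11 (not isolated)
Conditions: BnMe3NF (anhydrous), MeI (excess), 4 Å MS, THF, −20 °C → rt
Reagents that add atoms: methyl iodide, CI
Why: In this fluoride-triggered regiospecific alkylation of a silyl enol ether the naked C3–C4 enolate should be methylated faster than it exchanges protons, with MeI reaching C4 on the convex β face anti to the C5 aryl and the endo lactone (trans C4/C5), while the C2–H, lying near the carbonyl plane, is left alone.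

Step 7
Reactants: 12 C3 ketone; 13 1-bromo-2,4,5-trimethoxybenzene
Product: 16 tertiary benzylic alcohol; C3-Ar β; C3-OH α, via aryllithium 14 (not isolated), via arylcerium dichloride 15 (not isolated)
Conditions: 13, n-BuLi, THF, −78 °C; CeCl3 (anhydrous), −78 °C; then 12, −78 °C; aq. NH4Cl
Reagents that add atoms: none
Why: In this organocerium 1,2-addition the weakly basic, oxophilic aryl reagent should add to the hindered enolisable ketone without disturbing C2 or C4 and faster than to the lactone at −78 °C, entering axially from the β face because the axial C2 methyl blocks the α side.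

Step 8
Reactants: 16 tertiary benzylic alcohol
Product: 17 C3-deoxy lactone acetal; C3-H β; C3-Ar α
Conditions: Et3SiH (excess), TFA, CH2Cl2, −78 → −20 °C
Reagents that add atoms: none
Why: In this ionic hydrogenation the trimethoxyphenyl group lets the tertiary alcohol ionise at low temperature where the acyloxy acetal is inert, and silane hydride should be delivered to the β face of the benzylic cation, anti to the axial C2 methyl and through a late transition state that already feels the equatorial aryl, which sets C3.

Step 9
Reactants: 17 C3-deoxy lactone acetal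
Product: 19 C6-quaternary lactone acetal; C6-CH2OBn (C11) β; C7 carbonyl α, via lithium lactone enolate 18 (not isolated)
Conditions: LDA, THF, −78 °C; then BnOCH2Cl, −78 → −20 °C
Reagents that add atoms: benzyl chloromethyl ether, ClCOCc1ccccc1
Why: In this alkylation of a γ-alkoxy-γ-lactone enolate C6–H is the only acidic C–H, and the cis-fused bicyclic enolate can accept the reactive electrophile only on its convex β face because the lactone tether holds C7 α, so quaternary C6 should form with C11 β and C7 α as in the target.

Step 10
Reactants: 19 C6-quaternary lactone acetal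
Product: 20 pseudo-acid (γ-hydroxy-γ-lactone; anomeric mixture) of the C1-aldehyde C6-acid
Conditions: 2 M aq. HCl, 1,4-dioxane, 80 °C
Reagents that add atoms: water, O
Why: Acid-catalysed acetal hydrolysis releases the auxiliary and gives the ring-closed pseudo-acid, whose cis-fused lactol form keeps the C1 aldehyde masked and so protects C1 from epimerisation next to the now immovable quaternary C6.

Step 11
Reactants: 20 pseudo-acid
Product: 22 methyl ester; C1-vinyl α; C6-CH2OBn β; C6-CO2Me α, via potassium vinyl carboxylate 21 (not isolated)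
Conditions: Ph3PCH3Br, KOt-Bu (ylide in excess), THF, 0 °C; then MeI, DMF, rt
Reagents that add atoms: methyltriphenylphosphonium bromide, C[P+](c1ccccc1)(c1ccccc1)c1ccccc1.[Br-]; methyl iodide, CI
Why: In this Wittig methylenation base opens the lactol to the carboxylate aldehyde, the unstabilised ylide should olefinate the aldehyde faster than C1 enolises, and the crowded carboxylate is then esterified by SN2 attack on MeI, which does not feel the hindrance at C6.

Step 12
Reactants: 22 vinyl benzyl ether ester
Product: 23 β-hydroxy ester; C1-ethyl α; C6-CH2OH β; C6-CO2Me α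
Conditions: H2 (1 atm), Pd(OH)2/C, EtOAc–MeOH, rt
Reagents that add atoms: none
Why: Heterogeneous hydrogenation saturates the monosubstituted alkene and hydrogenolyses the benzyl ether in the same operation without touching any stereocentre.

Step 13
Reactants: 23 β-hydroxy ester
Product: 24 α-formyl ester; C6-CHO (C11) β
Conditions: Dess–Martin periodinane, CH2Cl2, rt
Reagents that add atoms: none
Why: Dess–Martin oxidation of the neopentyl primary alcohol under non-basic conditions should give the non-enolisable formyl ester without retro-aldol or deformylation.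

Step 14
Reactants: 24 α-formyl ester
Product: 25 α-ethynyl ester; C6-C≡CH (C11≡C10) β
Conditions: TMSCHN2, LDA, THF, −78 °C → rt
Reagents that add atoms: trimethylsilyldiazomethane, C[Si](C)(C)C=[N+]=[N-]
Why: In this Colvin rearrangement (Seyferth–Gilbert type homologation) the lithiated silyldiazomethane adds to the aldehyde, loss of silanolate and nitrogen gives an alkylidene carbene whose 1,2-hydrogen shift forms the terminal alkyne, and the alkoxide-free medium avoids retro-Claisen loss of the formyl group.

Step 15
Reactants: 25 α-ethynyl ester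
Product: 26 ethynyl neopentyl alcohol; C6-CH2OH (C7) α
Conditions: LiAlH4, THF, 0 °C → rt
Reagents that add atoms: none
Why: Hydride reduction takes the hindered ester to the primary alcohol, and an isolated terminal alkyne is not hydroaluminated under these conditions.

Step 16
Reactants: 26 ethynyl neopentyl alcohol; 27 N,2-dimethoxy-N-methylacetamide
Product: 29 ynone alcohol; C6-C≡C-C(=O)CH2OMe β; C7H2OH α, via dilithio alkoxide acetylide 28 (not isolated)
Conditions: n-BuLi (2.1 equiv), THF, −78 → 0 °C; then 27, −78 °C; cold 1 M HCl quench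
Reagents that add atoms: none
Why: In this acylation of a lithium acetylide with a Weinreb amide the chelated tetrahedral adduct prevents over-addition, the neopentyl alkoxide is a spectator, and the cold acidic quench keeps the liberated amine from adding to the ynone.

Step 17
Reactants: 29 ynone alcohol
Product: 30 ynone aldehyde; C7HO α
Conditions: Dess–Martin periodinane, CH2Cl2, rt
Reagents that add atoms: none
Why: Dess–Martin oxidation converts the neopentyl alcohol into the non-enolisable aldehyde without affecting the ynone.

Step 18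
Reactants: 30 ynone aldehyde
Product: 32 Tatanan B, via methoxyenone aldehyde 31 (not isolated)
Conditions: K2CO3 (cat.), MeOH, 0 °C → rt
Reagents that add atoms: methanol, CO
Why: Base-catalysed oxa-Michael addition of methanol puts OMe on the ynone β-carbon C11 as dictated by the C9 carbonyl, the enol ether isomers interconvert by reversible methoxide addition, and only the isomer with C6 and C9 cis can close the six-membered ring by intramolecular aldol condensation of C8 onto the C7 aldehyde, so the spiro centre set in step 9 is carried unchanged into the dienone.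

## Compound list

1 | 2,4,5-trimethoxybenzaldehyde | COc1cc(OC)c(C=O)cc1OC | starting material
2 | diethyl (2-oxobutyl)phosphonate | CCC(=O)CP(=O)(OCC)OCC | starting material
3 | (E)-1-(2,4,5-trimethoxyphenyl)pent-1-en-3-one | CCC(=O)/C=C/c1cc(OC)c(OC)cc1OC | intermediate
4 | (2Z,4E)-3-(TBS-oxy)-5-(2,4,5-trimethoxyphenyl)penta-2,4-diene | C/C=C(O[Si](C)(C)C(C)(C)C)/C=C/c1cc(OC)c(OC)cc1OC | intermediate
5 | furfural | O=Cc1ccco1 | starting material
6 | furfural endoperoxide | O=CC12C=CC(OO1)O2 | intermediate
7 | 5-hydroxy-2(5H)-furanone | O=C1C=CC(O)O1 | intermediate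
8 | (−)-menthol | CC(C)[C@@H]1CC[C@@H](C)C[C@H]1O | starting material
9 | (5R)-5-(l-menthyloxy)-2(5H)-furanone | O=C1C=C[C@H](O[C@@H]2C[C@H](C)CC[C@H]2C(C)C)O1 | intermediate
10 | Diels–Alder adduct (C3–C4 silyl enol ether) | O1[C@@H](O[C@@H]3C[C@H](C)CC[C@H]3C(C)C)[C@@H]2[C@H](C)C(O[Si](C)(C)C(C)(C)C)=C[C@H](c3cc(OC)c(OC)cc3OC)[C@@H]2C1=O | intermediate
11 | benzyltrimethylammonium C3–C4 enolate | O1[C@@H](O[C@@H]3C[C@H](C)CC[C@H]3C(C)C)[C@@H]2[C@H](C)C([O-])=C[C@H](c3cc(OC)c(OC)cc3OC)[C@@H]2C1=O.C[N+](C)(C)Cc1ccccc1 | intermediate
12 | C3 ketone, C4-Me β | O1[C@@H](O[C@@H]3C[C@H](C)CC[C@H]3C(C)C)[C@@H]2[C@H](C)C(=O)[C@@H](C)[C@H](c3cc(OC)c(OC)cc3OC)[C@@H]2C1=O | intermediate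
13 | 1-bromo-2,4,5-trimethoxybenzene | COc1cc(OC)c(Br)cc1OC | starting material
14 | 2,4,5-trimethoxyphenyllithium | COc1cc(OC)c([Li])cc1OC | intermediate
15 | 2,4,5-trimethoxyphenylcerium dichloride | COc1cc(OC)c([Ce](Cl)Cl)cc1OC | intermediate
16 | C3 tertiary benzylic alcohol | O1[C@@H](O[C@@H]3C[C@H](C)CC[C@H]3C(C)C)[C@@H]2[C@H](C)[C@@](O)(c3cc(OC)c(OC)cc3OC)[C@@H](C)[C@H](c3cc(OC)c(OC)cc3OC)[C@@H]2C1=O | intermediate
17 | C3-deoxy lactone acetal | O1[C@@H](O[C@@H]3C[C@H](C)CC[C@H]3C(C)C)[C@@H]2[C@H](C)[C@H](c3cc(OC)c(OC)cc3OC)[C@@H](C)[C@H](c3cc(OC)c(OC)cc3OC)[C@@H]2C1=O | intermediate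
18 | lithium lactone enolate | O1[C@@H](O[C@@H]3C[C@H](C)CC[C@H]3C(C)C)[C@@H]2[C@H](C)[C@H](c3cc(OC)c(OC)cc3OC)[C@@H](C)[C@H](c3cc(OC)c(OC)cc3OC)C2=C1[O-].[Li+] | intermediate
19 | C6-(benzyloxymethyl) lactone acetal | O1[C@@H](O[C@@H]3C[C@H](C)CC[C@H]3C(C)C)[C@@H]2[C@H](C)[C@H](c3cc(OC)c(OC)cc3OC)[C@@H](C)[C@H](c3cc(OC)c(OC)cc3OC)[C@]2(COCc3ccccc3)C1=O | intermediate
20 | pseudo-acid (γ-hydroxy lactone) | O1C(O)[C@@H]2[C@H](C)[C@H](c3cc(OC)c(OC)cc3OC)[C@@H](C)[C@H](c3cc(OC)c(OC)cc3OC)[C@]2(COCc3ccccc3)C1=O | intermediate
21 | potassium vinyl carboxylate | C=C[C@@H]1[C@H](C)[C@H](c2cc(OC)c(OC)cc2OC)[C@@H](C)[C@H](c2cc(OC)c(OC)cc2OC)[C@]1(COCc2ccccc2)C(=O)[O-].[K+] | intermediate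
22 | vinyl benzyl ether methyl ester | C=C[C@@H]1[C@H](C)[C@H](c2cc(OC)c(OC)cc2OC)[C@@H](C)[C@H](c2cc(OC)c(OC)cc2OC)[C@]1(COCc2ccccc2)C(=O)OC | intermediate
23 | ethyl β-hydroxy ester | CC[C@@H]1[C@H](C)[C@H](c2cc(OC)c(OC)cc2OC)[C@@H](C)[C@H](c2cc(OC)c(OC)cc2OC)[C@]1(CO)C(=O)OC | intermediate
24 | α-formyl ester | CC[C@@H]1[C@H](C)[C@H](c2cc(OC)c(OC)cc2OC)[C@@H](C)[C@H](c2cc(OC)c(OC)cc2OC)[C@]1(C=O)C(=O)OC | intermediate
25 | α-ethynyl ester | CC[C@@H]1[C@H](C)[C@H](c2cc(OC)c(OC)cc2OC)[C@@H](C)[C@H](c2cc(OC)c(OC)cc2OC)[C@]1(C#C)C(=O)OC | intermediate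
26 | ethynyl neopentyl alcohol | CC[C@@H]1[C@H](C)[C@H](c2cc(OC)c(OC)cc2OC)[C@@H](C)[C@H](c2cc(OC)c(OC)cc2OC)[C@]1(C#C)CO | intermediate
27 | N,2-dimethoxy-N-methylacetamide | COCC(=O)N(C)OC | starting material
28 | dilithio alkoxide acetylide | CC[C@@H]1[C@H](C)[C@H](c2cc(OC)c(OC)cc2OC)[C@@H](C)[C@H](c2cc(OC)c(OC)cc2OC)[C@]1(C#C[Li])CO[Li] | intermediate
29 | ynone alcohol | CC[C@@H]1[C@H](C)[C@H](c2cc(OC)c(OC)cc2OC)[C@@H](C)[C@H](c2cc(OC)c(OC)cc2OC)[C@]1(C#CC(=O)COC)CO | intermediate
30 | ynone aldehyde | CC[C@@H]1[C@H](C)[C@H](c2cc(OC)c(OC)cc2OC)[C@@H](C)[C@H](c2cc(OC)c(OC)cc2OC)[C@]1(C#CC(=O)COC)C=O | intermediate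
31 | (E)-β-methoxyenone aldehyde (C6 and C9 cis) | CC[C@@H]1[C@H](C)[C@H](c2cc(OC)c(OC)cc2OC)[C@@H](C)[C@H](c2cc(OC)c(OC)cc2OC)[C@]1(/C(OC)=C\C(=O)COC)C=O | intermediate
32 | Tatanan B | CC[C@@H]1[C@H](C)[C@H](c2cc(OC)c(OC)cc2OC)[C@@H](C)[C@H](c2cc(OC)c(OC)cc2OC)[C@]12C=C(OC)C(=O)C=C2OC | target

## Step count and risks

Total step count: 18. Longest linear sequence: 16 steps (1, 2, 5–18). The branch through steps 3 and 4 is of equal length.

**Step 5.**
- What may go wrong: the cycloaddition may be too slow at temperatures the silyloxy diene tolerates. The exo mode may also compete, which would invert C2 and C5 relative to C1 and C6.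
- Fallback: an anionic Michael–Michael sequence that sets out from enone 3 and butenolide 9 and returns at ketone 12.
- Enone 3 is deprotonated at C2 with LiHMDS (THF, −78 °C) to the cross-conjugated lithium (Z)-dienolate F1.
- Addition of 9 should give, by conjugate addition anti to the menthyloxy group, the lithium lactone enolate F2.
- On warming, F2 should close C6 onto C5 in a lithium-bridged, endo-like intramolecular Michael addition, giving the bicyclic lithium C3–C4 enolate F3.
- MeI/DMPU then methylates C4 on the β face and delivers 12. Steps 2, 5 and 6 are bypassed.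

**Step 8.**
- What may go wrong: the benzylic cation may lose the axial C4 proton faster than it takes up hydride, and re-protonation of the resulting styrene would scramble C4. Hydride delivery to the α face would invert C3.
- Fallback: a radical deoxygenation that sets out from 16 and returns at 17.
- The alkoxide of 16 (KHMDS, THF, −78 °C) is acylated with methyl chlorooxoacetate to the tertiary methyl oxalate F4.
- F4 is reduced with Bu3SnH and Et3B/air in toluene at rt. The planar benzylic radical cannot lose a neighbouring proton and should take hydrogen from the stannane on the β face.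

**Step 9.**
- What may go wrong: C–C bond formation at the crowded enolate carbon may be slow, and the hard chloromethyl ether may alkylate on oxygen.
- Fallback: an aldol route that sets out from 17 and returns at 19.
- The enolate (LDA, THF, −78 °C) is treated with gaseous monomeric formaldehyde, a small electrophile that reacts at carbon. This should give the hydroxymethyl lactone F5 with the same convex-face selectivity.
- F5 is benzylated under acid catalysis (benzyl 2,2,2-trichloroacetimidate, TfOH cat., CH2Cl2, 0 °C) to 19.

## Further compounds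

F1 | step 5 | lithium (Z)-dienolate of enone 3 | C/C=C([O-])/C=C/c1cc(OC)c(OC)cc1OC.[Li+]
F2 | step 5 | lithium lactone enolate after the first Michael addition | O1[C@@H](O[C@@H]3C[C@H](C)CC[C@H]3C(C)C)[C@@H](C=C1[O-])[C@H](C)C(=O)/C=C/c3cc(OC)c(OC)cc3OC.[Li+]
F3 | step 5 | bicyclic lithium C3–C4 enolate | O1[C@@H](O[C@@H]3C[C@H](C)CC[C@H]3C(C)C)[C@@H]2[C@H](C)C([O-])=C[C@H](c3cc(OC)c(OC)cc3OC)[C@@H]2C1=O.[Li+]
F4 | step 8 | tertiary methyl oxalate of 16 | O1[C@@H](O[C@@H]3C[C@H](C)CC[C@H]3C(C)C)[C@@H]2[C@H](C)[C@@](OC(=O)C(=O)OC)(c3cc(OC)c(OC)cc3OC)[C@@H](C)[C@H](c3cc(OC)c(OC)cc3OC)[C@@H]2C1=O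
F5 | step 9 | C6-hydroxymethyl lactone acetal | O1[C@@H](O[C@@H]3C[C@H](C)CC[C@H]3C(C)C)[C@@H]2[C@H](C)[C@H](c3cc(OC)c(OC)cc3OC)[C@@H](C)[C@H](c3cc(OC)c(OC)cc3OC)[C@]2(CO)C1=O
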